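**Retrosynthetic overview**

- Structural handle: in the γ-butyrolactone ring (O1–C2(=O)–C3–C4–C5H2), the adjacent carbons C3 and C4 each carry one exocyclic carbon. C3 bears the =CH of the syringylidene unit. C4, the only stereocentre (R), bears the CH2 of the 3,4,5-trimethoxybenzyl group. A butenolide that takes a nucleophile at C4 and an electrophile at C3 leaves exactly this pattern.
- Late disconnections: phenol ⇐ MOM ether; (E)-C3=CH ⇐ β-hydroxy lactone (E1cB); ring C5H2 ⇐ acetal carbon C5 carrying an l-menthyloxy auxiliary; benzylic CH2 ⇐ 1,3-dithiane carbon.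
- Key disconnection: the C4–C(dithiane) and C3–C(carbinol) bonds are cut together. This gives (5R)-5-(l-menthyloxy)butenolide, a lithiated 2-aryl-1,3-dithiane and MOM-protected syringaldehyde.
- Ring order: the lactone is the only ring built for the target, and it comes first (furan of furfural → butenolide). It serves as the stereochemical template and is opened once and reclosed at once when the auxiliary is removed. Both arenes are bought, and the dithiane is a temporary ring.

Key step: step 5

Assumption: the carbinol carbon ArCH(O–) of 12–17 is expected as an epimer mixture. It is written without configuration and carried on unseparated, because step 8 turns it into an sp2 carbon.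

**Step 1**
Reactants: 1 furfural
Product: 3 5-hydroxyfuran-2(5H)-one (racemic), via furfural endoperoxide 2 (not isolated)
Conditions: O2, hν (visible), cat. rose bengal, MeOH, 0–20 °C
Reagents that add atoms: dioxygen, O=O
Why: Dye-sensitised singlet-oxygen [4+2] cycloaddition to the furan (furan photooxygenation) gives endoperoxide 2, whose formyl group is attacked by methanol and leaves as methyl formate while the O–O bond breaks to give the lactone carbonyl and the C5 hydroxyl, C5 being formed racemic and configurationally labile.

**Step 2**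
Reactants: 3 5-hydroxyfuran-2(5H)-one; 4 l-menthol
Product: 5 (5R)-5-(l-menthyloxy)furan-2(5H)-one
Conditions: cat. CSA, toluene, reflux, Dean–Stark; crystallisation from petroleum ether, −20 °C; mother liquor re-equilibrated with cat. CSA and crystallised again
Reagents that add atoms: none
Why: Acid-catalysed acetalisation of the pseudo-acid with removal of water gives both C5 epimers, which interconvert under the acid catalyst, and C5 is set by selective crystallisation of the 5R diastereomer with recycling of the equilibrated mother liquor.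

**Step 3**
Reactants: 6 3,4,5-trimethoxybenzaldehyde
Product: 7 2-(3,4,5-trimethoxyphenyl)-1,3-dithiane
Conditions: HS(CH2)3SH, cat. BF3·OEt2, CH2Cl2, 0 °C → rt
Reagents that add atoms: propane-1,3-dithiol, SCCCS
Why: Lewis-acid-catalysed dithioacetalisation of an aromatic aldehyde is driven by formation of the six-membered dithiane and creates no stereocentre.

**Step 4**
Reactants: 8 syringaldehyde
Product: 9 3,5-dimethoxy-4-(methoxymethoxy)benzaldehyde
Conditions: MOMCl, i-Pr2NEt, CH2Cl2, 0 °C → rt
Reagents that add atoms: chloromethyl methyl ether (MOMCl), COCCl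
Why: Williamson-type O-alkylation of the phenol by the reactive chloromethyl ether installs a MOM acetal that should withstand lithium enolates, nickel boride, hydroxide/borohydride and amine bases, and that is later removed by acid, whereas hydrogenolysis of a benzyl ether would endanger the final alkene.

**Step 5**
Reactants: 7 2-(3,4,5-trimethoxyphenyl)-1,3-dithiane; 5 (5R)-5-(l-menthyloxy)furan-2(5H)-one; 9 3,5-dimethoxy-4-(methoxymethoxy)benzaldehyde
Product: 12 (3S,4R,5R)-3-{[3,5-dimethoxy-4-(methoxymethoxy)phenyl](hydroxy)methyl}-5-(l-menthyloxy)-4-[2-(3,4,5-trimethoxyphenyl)-1,3-dithian-2-yl]dihydrofuran-2(3H)-one (carbinol epimers), via 2-lithio-dithiane 10 (not isolated), via lithium enolate 11 (not isolated)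
Conditions: 7, n-BuLi, THF, −78 → −20 °C; recool to −78 °C, add 5 in THF; then 9 in THF, −78 °C; AcOH/THF quench at −78 °C
Reagents that add atoms: n-butyllithium, [Li]CCCC (supplies only the lithium of intermediates 10 and 11; nothing from it remains in 12)
Why: n-BuLi removes the C2–H of 7 to give the sulfur- and aryl-stabilised carbanion 10, which adds in Michael fashion to C4 of butenolide 5, and the lithium enolate 11 released in this way attacks the formyl carbon of the non-enolisable aldehyde 9, so that the C4–C(dithiane) and C3–C(carbinol) bonds are both formed in one flask. The closest known reaction type is the tandem conjugate addition–enolate trapping of lithiated 2-aryl-1,3-dithianes on butenolides and 5-alkoxybutenolides with aldehydes or benzyl halides, so this is an application of that chemistry to a new set of arenes. No ring is closed, since the lactone ring is present from the start and only serves as a flat, rigid template. C4 is controlled by the C5 menthyloxy group, which covers one face of the butenolide so that 10 enters anti to it (4,5-trans, 4R, the configuration of the target); C3 is controlled by the new and very bulky C4 dithianyl group, which sends the aldehyde to the opposite face of 11 (3,4-trans, 3S); the carbinol carbon is not controlled and need not be, as it becomes sp2 in step 8. The step needs 1,4- over 1,2-addition and addition over removal of the acidic C5–H of 5, and both should be secured by the soft, delocalised and sterically demanding character of 10 at −78 °C. As the aldol with the electron-rich aldehyde is reversible, the lithium alkoxide is protonated with AcOH at −78 °C before warming.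

**Step 6**
Reactants: 12 tandem adduct
Product: 13 (3S,4R,5R)-3-{[3,5-dimethoxy-4-(methoxymethoxy)phenyl](hydroxy)methyl}-5-(l-menthyloxy)-4-(3,4,5-trimethoxybenzyl)dihydrofuran-2(3H)-one
Conditions: NiCl2·6H2O, NaBH4 (portionwise), MeOH–THF, 0 °C → rt; filtration through Celite
Reagents that add atoms: none
Why: Reductive desulfurisation with nickel boride generated in situ, the mild counterpart of Raney nickel hydrogenolysis, should replace both benzylic C–S bonds by C–H without cleaving the benzylic C–OH bond, the MOM ether or the lactone acetal, and it touches no stereocentre.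

**Step 7**
Reactants: 13 desulfurised menthyloxy lactone
Product: 16 (3S,4R)-3-{[3,5-dimethoxy-4-(methoxymethoxy)phenyl](hydroxy)methyl}-4-(3,4,5-trimethoxybenzyl)dihydrofuran-2(3H)-one, via formyl carboxylate 14 (not isolated), via dihydroxy acid 15 (not isolated)
Conditions: NaBH4 (present from the outset), aq KOH, MeOH, 0 °C → rt; then 1 M HCl to pH 3, 0 °C → rt, EtOAc
Reagents that add atoms: potassium hydroxide, [K+].[OH-] (potassium of 14 and one carboxyl oxygen of 14 and 15; one oxygen leaves again as water on lactonisation)
Why: Saponification of the acylal-type lactone frees the C5 hemiacetal, which collapses to aldehyde 14 with loss of menthoxide, the borohydride already present reduces this aldehyde before C4 can enolise, and mild acidification of 15 closes the γ-lactone through the primary hydroxyl (5-exo-trig lactonisation, favoured over a β-lactone through the carbinol), so that C3 and C4 keep their configuration and C5 becomes the ring OCH2.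

**Step 8**
Reactants: 16 β-hydroxy lactone
Product: 18 (3E,4R)-3-[3,5-dimethoxy-4-(methoxymethoxy)benzylidene]-4-(3,4,5-trimethoxybenzyl)dihydrofuran-2(3H)-one, via benzylic mesylate 17 (not isolated)
Conditions: MsCl, Et3N, CH2Cl2, 0 °C; then DBU, 0 °C → rt (one pot)
Reagents that add atoms: methanesulfonyl chloride, CS(=O)(=O)Cl (present only in intermediate 17; expelled again on the way to 18)
Why: Mesylation of the secondary benzylic alcohol followed by DBU-induced E1cB elimination through the lactone enolate lets both carbinol epimers converge on the conjugated, thermodynamically preferred E-arylidene lactone with the aryl group turned away from the carbonyl, while C4–H is not activated by the carbonyl and 4R should therefore be retained.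

**Step 9**
Reactants: 18 MOM-protected arylidene lactone
Product: 19 (3E,4R)-3-(4-hydroxy-3,5-dimethoxybenzylidene)-4-(3,4,5-trimethoxybenzyl)dihydrofuran-2(3H)-one (CNP0198204.1)
Conditions: cat. conc. aq HCl, MeOH–THF, 40 °C
Reagents that add atoms: none
Why: Acid-catalysed acetal exchange of the aryl MOM ether with methanol frees the phenol, while the lactone, the trisubstituted alkene, the methyl ethers and the non-acidic C4 stereocentre are inert under these conditions.

**Compound list**

| No. | Name | SMILES | Role |
|---|---|---|---|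
| 1 | furfural | O=Cc1ccco1 | starting material |
| 2 | 1-formyl-2,3,7-trioxabicyclo[2.2.1]hept-5-ene (furfural endoperoxide, racemic) | O=CC12OOC(O1)C=C2 | intermediate |
| 3 | 5-hydroxyfuran-2(5H)-one (racemic) | O=C1OC(O)C=C1 | intermediate |
| 4 | l-menthol, (1R,2S,5R)-2-isopropyl-5-methylcyclohexan-1-ol | CC(C)[C@@H]1CC[C@@H](C)C[C@H]1O | starting material |
| 5 | (5R)-5-(l-menthyloxy)furan-2(5H)-one | O=C1O[C@@H](O[C@@H]2C[C@H](C)CC[C@H]2C(C)C)C=C1 | intermediate |
| 6 | 3,4,5-trimethoxybenzaldehyde | COc1cc(C=O)cc(OC)c1OC | starting material |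
| 7 | 2-(3,4,5-trimethoxyphenyl)-1,3-dithiane | COc1cc(C2SCCCS2)cc(OC)c1OC | intermediate |
| 8 | syringaldehyde (4-hydroxy-3,5-dimethoxybenzaldehyde) | COc1cc(C=O)cc(OC)c1O | starting material |
| 9 | 3,5-dimethoxy-4-(methoxymethoxy)benzaldehyde | COCOc1c(OC)cc(C=O)cc1OC | intermediate |
| 10 | 2-lithio-2-(3,4,5-trimethoxyphenyl)-1,3-dithiane | [Li]C1(c2cc(OC)c(OC)c(OC)c2)SCCCS1 | intermediate |
| 11 | lithium enolate of the (4R,5R) conjugate adduct | [Li]OC1=C[C@@H](C2(c3cc(OC)c(OC)c(OC)c3)SCCCS2)[C@H](O[C@@H]2C[C@H](C)CC[C@H]2C(C)C)O1 | intermediate |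
| 12 | (3S,4R,5R)-3-{[3,5-dimethoxy-4-(methoxymethoxy)phenyl](hydroxy)methyl}-5-(l-menthyloxy)-4-[2-(3,4,5-trimethoxyphenyl)-1,3-dithian-2-yl]dihydrofuran-2(3H)-one | COCOc1c(OC)cc(C(O)[C@H]2C(=O)O[C@@H](O[C@@H]3C[C@H](C)CC[C@H]3C(C)C)[C@@H]2C4(c3cc(OC)c(OC)c(OC)c3)SCCCS4)cc1OC | intermediate |
| 13 | (3S,4R,5R)-3-{[3,5-dimethoxy-4-(methoxymethoxy)phenyl](hydroxy)methyl}-5-(l-menthyloxy)-4-(3,4,5-trimethoxybenzyl)dihydrofuran-2(3H)-one | COCOc1c(OC)cc(C(O)[C@H]2C(=O)O[C@@H](O[C@@H]3C[C@H](C)CC[C@H]3C(C)C)[C@@H]2Cc2cc(OC)c(OC)c(OC)c2)cc1OC | intermediate |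
| 14 | potassium (2S,3R)-2-{[3,5-dimethoxy-4-(methoxymethoxy)phenyl](hydroxy)methyl}-3-formyl-4-(3,4,5-trimethoxyphenyl)butanoate | COCOc1c(OC)cc(C(O)[C@@H](C(=O)[O-])[C@H](C=O)Cc2cc(OC)c(OC)c(OC)c2)cc1OC.[K+] | intermediate |
| 15 | (2S,3R)-2-{[3,5-dimethoxy-4-(methoxymethoxy)phenyl](hydroxy)methyl}-3-(hydroxymethyl)-4-(3,4,5-trimethoxyphenyl)butanoic acid | COCOc1c(OC)cc(C(O)[C@@H](C(=O)O)[C@H](CO)Cc2cc(OC)c(OC)c(OC)c2)cc1OC | intermediate |
| 16 | (3S,4R)-3-{[3,5-dimethoxy-4-(methoxymethoxy)phenyl](hydroxy)methyl}-4-(3,4,5-trimethoxybenzyl)dihydrofuran-2(3H)-one | COCOc1c(OC)cc(C(O)[C@H]2C(=O)OC[C@@H]2Cc2cc(OC)c(OC)c(OC)c2)cc1OC | intermediate |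
| 17 | methanesulfonate of 16 | COCOc1c(OC)cc(C(OS(C)(=O)=O)[C@H]2C(=O)OC[C@@H]2Cc2cc(OC)c(OC)c(OC)c2)cc1OC | intermediate |
| 18 | (3E,4R)-3-[3,5-dimethoxy-4-(methoxymethoxy)benzylidene]-4-(3,4,5-trimethoxybenzyl)dihydrofuran-2(3H)-one | COCOc1c(OC)cc(/C=C2/C(=O)OC[C@@H]2Cc2cc(OC)c(OC)c(OC)c2)cc1OC | intermediate |
| 19 | (3E,4R)-3-(4-hydroxy-3,5-dimethoxybenzylidene)-4-(3,4,5-trimethoxybenzyl)dihydrofuran-2(3H)-one | COc1cc(/C=C2/C(=O)OC[C@@H]2Cc2cc(OC)c(OC)c(OC)c2)cc(OC)c1O | target |

Total step count: 9
Longest linear sequence: 7 steps (1, 2, 5, 6, 7, 8, 9, from furfural)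

**Steps most likely to fail**

**1. Step 5.**
- What may go wrong: capture of the hindered enolate by the electron-rich aldehyde may be incomplete or may reverse on warming. The carbanion may also attack the lactone carbonyl or remove the C5–H of the butenolide.
- Fallback (sets out from 5 and 7, returns at 12): the two bond formations are decoupled.
  - The conjugate addition is run as before, but enolate 11 is silylated with TMSCl at −78 °C. This gives the ketene acetal (2R,3R)-2-(l-menthyloxy)-3-[2-(3,4,5-trimethoxyphenyl)-1,3-dithian-2-yl]-5-(trimethylsilyloxy)-2,3-dihydrofuran F1, which is freed from salts by a non-aqueous work-up.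
  - F1 is then combined with aldehyde 9 and BF3·OEt2 in CH2Cl2 at −78 °C (Mukaiyama aldol).
  - This addition is irreversible and runs through an open transition state. It should again take place anti to the C4 substituent, and aqueous work-up gives 12.

**2. Step 7.**
- What may go wrong: hydroxide may trigger retro-aldol cleavage of the C3–carbinol bond. The transient aldehyde may enolise at C4 before hydride arrives, which would erode the enantiomeric purity of the only stereocentre that is kept. Acidification may also cost the MOM group or ionise the benzylic carbinol.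
- Fallback (sets out from 5 and 7, returns at 16): the auxiliary is removed before the carbinol exists.
  - The conjugate addition is quenched with AcOH instead of the aldehyde. This gives (4R,5R)-5-(l-menthyloxy)-4-[2-(3,4,5-trimethoxyphenyl)-1,3-dithian-2-yl]dihydrofuran-2(3H)-one F2.
  - Nickel desulfurisation (nickel boride or Raney nickel) converts F2 into (4R,5R)-5-(l-menthyloxy)-4-(3,4,5-trimethoxybenzyl)dihydrofuran-2(3H)-one F3.
  - KOH/NaBH4 followed by acid gives (R)-4-(3,4,5-trimethoxybenzyl)dihydrofuran-2(3H)-one F4. Its enantiomeric purity can be checked at this stage.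
  - The LDA enolate of F4 (THF, −78 °C) is added to aldehyde 9 anti to the C4 benzyl group, which gives 16.

**3. Step 6.**
- What may go wrong: C–S hydrogenolysis at the congested quaternary benzylic carbon may stall after the first bond. Material may be lost by adsorption on the nickel solid. The basic borohydride medium may start retro-aldol cleavage. Premature opening of the acylal followed by reduction would only lead on towards 16.
- Fallback (sets out from 6, with 5 and 9, and returns at 13): the benzyl anion equivalent is exchanged for one that can be removed by a homogeneous, neutral radical chain.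
  - Aldehyde 6 is condensed with thiophenol (BF3·OEt2, CH2Cl2) to give 5-[bis(phenylsulfanyl)methyl]-1,2,3-trimethoxybenzene F5.
  - F5 is lithiated with n-BuLi and taken through the same sequence with 5 and then 9. This gives the adduct (3S,4R,5R)-4-[bis(phenylsulfanyl)(3,4,5-trimethoxyphenyl)methyl]-3-{[3,5-dimethoxy-4-(methoxymethoxy)phenyl](hydroxy)methyl}-5-(l-menthyloxy)dihydrofuran-2(3H)-one F6.
  - Bu3SnH/AIBN in refluxing toluene then cleaves both C–SPh bonds through benzylic radicals and gives 13.

**Further compounds**
F1 | step 5 | (2R,3R)-2-(l-menthyloxy)-3-[2-(3,4,5-trimethoxyphenyl)-1,3-dithian-2-yl]-5-(trimethylsilyloxy)-2,3-dihydrofuran | C[Si](C)(C)OC1=C[C@@H](C2(c3cc(OC)c(OC)c(OC)c3)SCCCS2)[C@H](O[C@@H]2C[C@H](C)CC[C@H]2C(C)C)O1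
F2 | step 7 | (4R,5R)-5-(l-menthyloxy)-4-[2-(3,4,5-trimethoxyphenyl)-1,3-dithian-2-yl]dihydrofuran-2(3H)-one | O=C1C[C@@H](C2(c3cc(OC)c(OC)c(OC)c3)SCCCS2)[C@H](O[C@@H]2C[C@H](C)CC[C@H]2C(C)C)O1
F3 | step 7 | (4R,5R)-5-(l-menthyloxy)-4-(3,4,5-trimethoxybenzyl)dihydrofuran-2(3H)-one | O=C1C[C@@H](Cc2cc(OC)c(OC)c(OC)c2)[C@H](O[C@@H]2C[C@H](C)CC[C@H]2C(C)C)O1
F4 | step 7 | (R)-4-(3,4,5-trimethoxybenzyl)dihydrofuran-2(3H)-one | O=C1C[C@@H](Cc2cc(OC)c(OC)c(OC)c2)CO1
F5 | step 6 | 5-[bis(phenylsulfanyl)methyl]-1,2,3-trimethoxybenzene | COc1cc(C(Sc2ccccc2)Sc2ccccc2)cc(OC)c1OC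
F6 | step 6 | (3S,4R,5R)-4-[bis(phenylsulfanyl)(3,4,5-trimethoxyphenyl)methyl]-3-{[3,5-dimethoxy-4-(methoxymethoxy)phenyl](hydroxy)methyl}-5-(l-menthyloxy)dihydrofuran-2(3H)-one | COCOc1c(OC)cc(C(O)[C@H]2C(=O)O[C@@H](O[C@@H]3C[C@H](C)CC[C@H]3C(C)C)[C@@H]2C(Sc2ccccc2)(Sc2ccccc2)c2cc(OC)c(OC)c(OC)c2)cc1OC
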